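**Assumptions (one line):** atoms are referred to by germacrane numbering (C1–C15; target = 6R,7R,8S,10R, 4Z, angelate 2Z); rac‑glycidaldehyde diethyl acetal, (Z)‑3‑methylpent‑2‑en‑4‑yn‑1‑ol and angelic acid are taken as commercial. The route is a paper design, not experimentally validated.

## Retrosynthetic overview

1. Angelate: last‑step Yamaguchi acylation of the C8 alcohol.
2. 10‑membered carbocycle and α‑methylene‑γ‑lactone: formed together, last, by intramolecular CrCl2 Barbier allylation (C6–C7 bond) of a 2‑(bromomethyl)enoate onto a (Z)‑enal.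
3. Bromomethyl enoate: Morita–Baylis–Hillman reaction (C7–C11 bond) of an α‑silyloxy aldehyde with methyl acrylate, then SN2′ bromination.
4. 3(2H)‑Furanone (first ring): Au‑catalysed 5‑endo cyclisation of an α′‑hydroxy ynone, made by adding the acetylide of (Z)‑3‑methylpent‑2‑en‑4‑yn‑1‑ol (C2–C6 and C15, 4Z alkene built in) to an α‑hydroxy‑γ‑lactone (C1–C2 bond).
5. Lactone carrying C8 and C10: HKR‑resolved epoxide plus propionate dianion, then trans‑selective enolate hydroxylation.

## Forward route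

**Step 1**
Reactants: 1, rac‑2‑(diethoxymethyl)oxirane
Product: 2, (S)‑2‑(diethoxymethyl)oxirane
Conditions: (R,R)‑(salen)Co(III)OAc (0.5 mol%), H2O (0.55 equiv), 0 °C → rt; distil
Reagents that add atoms: none (water ends up only in the discarded diol)
Why: Jacobsen hydrolytic kinetic resolution; the (R,R)‑catalyst hydrolyses the (R)‑epoxide (same sense as epichlorohydrin and methyl glycidate) and leaves (S)‑2, which fixes C8.

**Step 2**
Reactants: 2; 3, propanoic acid
Product: 4, (5S)‑5‑(diethoxymethyl)‑3‑methyloxolan‑2‑one (C3 epimer mixture)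
Conditions: 3, LDA (2.1 equiv), THF/DMPU, 0 °C; add 2, rt → 45 °C; aq. citric acid (pH 4); PPTS (cat.), PhMe, 70 °C
Reagents that add atoms: propanoic acid (3), CCC(=O)O
Why: Creger‑type opening of the epoxide at its CH2 terminus by the propionate dianion, then lactonisation; C8 is not touched and the C3 epimers converge in step 3.

**Step 3**
Reactants: 4
Product: 5, (3R,5S)‑5‑(diethoxymethyl)‑3‑hydroxy‑3‑methyloxolan‑2‑one
Conditions: KHMDS, THF, −78 °C; 2‑(phenylsulfonyl)‑3‑phenyloxaziridine, −78 °C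
Reagents that add atoms: Davis oxaziridine, O=S(=O)(c1ccccc1)N1OC1c1ccccc1 (adds O)
Why: Davis enolate α‑hydroxylation; the oxidant approaches the planar lactone enolate anti to the C5 diethoxymethyl group, giving OH trans to it and setting C10 (R).

**Step 4**
Reactants: 6, (Z)‑3‑methylpent‑2‑en‑4‑yn‑1‑ol
Product: 7, (Z)‑triethyl[(3‑methylpent‑2‑en‑4‑yn‑1‑yl)oxy]silane
Conditions: TESCl, imidazole, CH2Cl2, 0 °C
Reagents that add atoms: TESCl, CC[Si](Cl)(CC)CC
Why: Silylation; masks the Z‑allylic OH, which would otherwise add to the ynone and give a furan.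

**Step 5**
Reactants: 5; 7
Product: 8, (2Z,7R,9S)‑10,10‑diethoxy‑7,9‑dihydroxy‑3,7‑dimethyl‑1‑(triethylsilyloxy)dec‑2‑en‑4‑yn‑6‑one (in equilibrium with its lactol)
Conditions: 7 (2.4 equiv), n‑BuLi (2.3 equiv), THF, −78 °C; add 5, −78 → −40 °C; AcOH quench at −78 °C
Reagents that add atoms: none beyond reactants 5 and 7
Why: Acetylide addition to the lactone carbonyl (C1–C2 bond); the first equivalent deprotonates the tertiary OH and the cold tetrahedral intermediate prevents over‑addition, so the ynone is released only on quench with no stereocentre affected.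

**Step 6**
Reactants: 8
Product: 9, (R)‑2‑[(S)‑3,3‑diethoxy‑2‑hydroxypropyl]‑2‑methyl‑5‑[(Z)‑4‑(triethylsilyloxy)but‑2‑en‑2‑yl]furan‑3(2H)‑one
Conditions: Ph3PAuNTf2 (3 mol%), PhMe, rt
Reagents that add atoms: none
Why: Au(I)‑catalysed 5‑endo‑dig oxa‑cyclisation of the α′‑hydroxy ynone; only the tertiary C10–OH can reach C3 through a five‑membered transition state (C8–OH would need a seven‑membered ring, C6–O is silylated).

**Step 7**
Reactants: 9
Product: 10, (R)‑2‑[(S)‑2‑(tert‑butyldimethylsilyloxy)‑3,3‑diethoxypropyl]‑2‑methyl‑5‑[(Z)‑4‑(triethylsilyloxy)but‑2‑en‑2‑yl]furan‑3(2H)‑one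
Conditions: TBSCl, imidazole, DMAP (cat.), DMF, rt → 35 °C
Reagents that add atoms: TBSCl, CC(C)(C)[Si](C)(C)Cl
Why: Silylation of the only free OH; TBSCl/imidazole is used instead of TBSOTf, which would ionise the acetal.

**Step 8**
Reactants: 10
Product: 11, (S)‑2‑(tert‑butyldimethylsilyloxy)‑3‑[(R)‑5‑((Z)‑4‑hydroxybut‑2‑en‑2‑yl)‑2‑methyl‑3‑oxo‑2,3‑dihydrofuran‑2‑yl]propanal
Conditions: TFA/H2O (9:1), CH2Cl2, 0 °C, ~1 h; NaHCO3
Reagents that add atoms: water, O
Why: Acid hydrolysis; the diethyl acetal and the primary allylic TES ether cleave faster than the secondary TBS ether, which is inductively deactivated by its neighbours.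

**Step 9**
Reactants: 11; 12, methyl acrylate
Product: 13, methyl (4S)‑4‑(tert‑butyldimethylsilyloxy)‑3‑hydroxy‑5‑[(R)‑5‑((Z)‑4‑hydroxybut‑2‑en‑2‑yl)‑2‑methyl‑3‑oxo‑2,3‑dihydrofuran‑2‑yl]‑2‑methylidenepentanoate (C3 epimers)
Conditions: 12 (excess), DABCO (1 equiv), MeOH (co‑solvent), rt, 3–5 d
Reagents that add atoms: methyl acrylate (12), C=CC(=O)OC
Why: Morita–Baylis–Hillman reaction forms C7–C11 at the reactive α‑silyloxy aldehyde; the new carbinol centre is erased in step 11, so its configuration is irrelevant.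

**Step 10**
Reactants: 13
Product: 14, methyl (4S)‑4‑(tert‑butyldimethylsilyloxy)‑3‑hydroxy‑5‑[(R)‑2‑methyl‑3‑oxo‑5‑((Z)‑4‑oxobut‑2‑en‑2‑yl)‑2,3‑dihydrofuran‑2‑yl]‑2‑methylidenepentanoate
Conditions: activated MnO2, CH2Cl2, rt
Reagents that add atoms: none
Why: MnO2 allylic oxidation; the primary allylic alcohol is oxidised much faster than the electron‑poor secondary MBH alcohol, and the Z geometry is retained.

**Step 11**
Reactants: 14
Product: 15, methyl (2Z,4S)‑2‑(bromomethyl)‑4‑(tert‑butyldimethylsilyloxy)‑5‑[(R)‑2‑methyl‑3‑oxo‑5‑((Z)‑4‑oxobut‑2‑en‑2‑yl)‑2,3‑dihydrofuran‑2‑yl]pent‑2‑enoate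
Conditions: NBS, Me2S, CH2Cl2, −20 °C → rt
Reagents that add atoms: NBS, O=C1CCC(=O)N1Br (adds Br)
Why: Corey–Kim‑type SN2′ bromination of the MBH alcohol gives the (Z)‑2‑(bromomethyl)enoate; the aldehyde is inert to the bromosulfonium reagent.

**Step 12**
Reactants: 15
Product: 16, 8‑O‑TBS macrocycle (TBS ether of 17; configuration at C6, C7, C8, C10 as in the target)
Conditions: CrCl2 (8 equiv), THF, rt, 1 mM (syringe‑pump addition); lactonises in situ (brief PPTS if hydroxy ester remains)
Reagents that add atoms: none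
Why: Intramolecular Nozaki–Hiyama‑type Barbier allylation; C7 of the allyl‑Cr(III) adds to the C6 aldehyde through a chair‑like transition state with both ring‑forming substituents pseudo‑equatorial (anti adduct, hence trans‑lactone after loss of MeOH), and the C8 silyloxy centre plus the rigid furanone bridge are relied on to select the face (macrocyclic stereocontrol), setting C6 and C7.

**Step 13**
Reactants: 16
Product: 17, (6R,7R,8S,10R)‑8‑hydroxy‑1‑oxo‑3,10‑epoxygermacra‑2,4Z,11(13)‑trien‑12,6‑olide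
Conditions: HF·pyridine, THF/pyridine, 0 °C → rt
Reagents that add atoms: none
Why: Acidic fluoride desilylation; these conditions avoid the base that would attack the α‑methylene lactone or trigger lactone migration to O8.

**Step 14**
Reactants: 17; 18, angelic acid
Product: 19, lychnopholide
Conditions: 18, 2,4,6‑Cl3C6H2COCl, Et3N, PhMe, rt; then 17, PhMe, 80 °C
Reagents that add atoms: angelic acid (18), C/C=C(/C)C(=O)O
Why: Yamaguchi mixed‑anhydride esterification without a nucleophilic catalyst, which acylates the hindered C8–OH while avoiding angelate‑to‑tiglate isomerisation.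

## Compound list

1 | rac‑2‑(diethoxymethyl)oxirane | CCOC(OCC)C1CO1 | starting material
2 | (S)‑2‑(diethoxymethyl)oxirane | CCOC(OCC)[C@@H]1CO1 | intermediate
3 | propanoic acid | CCC(=O)O | starting material
4 | (5S)‑5‑(diethoxymethyl)‑3‑methyloxolan‑2‑one | CCOC(OCC)[C@@H]1CC(C)C(=O)O1 | intermediate
5 | (3R,5S)‑5‑(diethoxymethyl)‑3‑hydroxy‑3‑methyloxolan‑2‑one | CCOC(OCC)[C@@H]1C[C@@](C)(O)C(=O)O1 | intermediate
6 | (Z)‑3‑methylpent‑2‑en‑4‑yn‑1‑ol | C#C/C(C)=C\CO | starting material
7 | (Z)‑triethyl[(3‑methylpent‑2‑en‑4‑yn‑1‑yl)oxy]silane | C#C/C(C)=C\CO[Si](CC)(CC)CC | intermediate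
8 | (2Z,7R,9S)‑10,10‑diethoxy‑7,9‑dihydroxy‑3,7‑dimethyl‑1‑(triethylsilyloxy)dec‑2‑en‑4‑yn‑6‑one | CCOC(OCC)[C@@H](O)C[C@@](C)(O)C(=O)C#C/C(C)=C\CO[Si](CC)(CC)CC | intermediate
9 | furanone alcohol (step 6 product) | CCOC(OCC)[C@@H](O)C[C@@]1(C)OC(/C(C)=C\CO[Si](CC)(CC)CC)=CC1=O | intermediate
10 | furanone C8‑OTBS ether | CCOC(OCC)[C@@H](O[Si](C)(C)C(C)(C)C)C[C@@]1(C)OC(/C(C)=C\CO[Si](CC)(CC)CC)=CC1=O | intermediate
11 | α‑silyloxy aldehyde / allylic alcohol | O=C[C@@H](O[Si](C)(C)C(C)(C)C)C[C@@]1(C)OC(/C(C)=C\CO)=CC1=O | intermediate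
12 | methyl acrylate | C=CC(=O)OC | starting material
13 | MBH adduct (C7 epimers) | COC(=O)C(=C)C(O)[C@@H](O[Si](C)(C)C(C)(C)C)C[C@@]1(C)OC(/C(C)=C\CO)=CC1=O | intermediate
14 | MBH adduct (Z)‑enal | COC(=O)C(=C)C(O)[C@@H](O[Si](C)(C)C(C)(C)C)C[C@@]1(C)OC(/C(C)=C\C=O)=CC1=O | intermediate
15 | (Z)‑2‑(bromomethyl)enoate enal | COC(=O)/C(CBr)=C/[C@@H](O[Si](C)(C)C(C)(C)C)C[C@@]1(C)OC(/C(C)=C\C=O)=CC1=O | intermediate
16 | 8‑O‑TBS macrocyclic lactone | C=C1C(=O)O[C@@H]2/C=C(/C)C3=CC(=O)[C@@](C)(C[C@H](O[Si](C)(C)C(C)(C)C)[C@@H]12)O3 | intermediate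
17 | C8 alcohol (8‑desacyl lychnopholide) | C=C1C(=O)O[C@@H]2/C=C(/C)C3=CC(=O)[C@@](C)(C[C@H](O)[C@@H]12)O3 | intermediate
18 | angelic acid, (Z)‑2‑methylbut‑2‑enoic acid | C/C=C(/C)C(=O)O | starting material
19 | lychnopholide | C=C1C(=O)O[C@@H]2/C=C(/C)C3=CC(=O)[C@@](C)(C[C@H](OC(=O)/C(C)=C\C)[C@@H]12)O3 | target

## Summary

**Total steps:** 14. **Longest linear sequence:** 13 (steps 1–3, then 5–14; step 4 is a one‑step side branch).

**Three steps most likely to fail, with fallbacks:**

1. **Step 12 (Cr‑Barbier macrocyclisation).** Risks are medium‑ring strain and the C6/C7 diastereomer obtained relative to C8; the facial selectivity is argued, not proven. Fallback: cyclise before the furanone exists. Keep C1–C3 as an alkyne with C1 as a protected carbinol (acetylide added to the DIBAL lactol of 5), run the Barbier closure on the more flexible 2‑en‑4‑yne, then oxidise C1 and form the furanone by transannular Au(I) cyclisation. If only the cis‑lactone (C6 epimer) forms, saponify and invert C6 by Mitsunobu relactonisation.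

2. **Step 8 (acetal hydrolysis next to OTBS without losing the TBS).** Fallback: change the C7 handle from acetal to protected alcohol. Start from commercial (S)‑γ‑(trityloxymethyl)‑γ‑butyrolactone (α‑methylation, then the same Davis hydroxylation), keep C6 as a TBS ether, and unveil C7 by detritylation and Dess–Martin oxidation (two extra steps).

3. **Step 9 (MBH on a hindered α‑silyloxy aldehyde bearing a base‑sensitive dienyl furanone).** Risks are slow reaction, C8 epimerisation and 4Z isomerisation by the amine. Fallback: make the same adduct without a nucleophilic amine by hydroalumination–aldol, adding the [α‑(methoxycarbonyl)vinyl]aluminium reagent from methyl propiolate and DIBAL‑H/NMO to aldehyde 11.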